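## Retrosynthetic overview

1. Fluoride removes three silyl groups last. Before that, two aryl ester C–O bonds join a catechol core to two equivalents of (2Z,4S,5S)-4,5-epoxyhex-2-enoate.
2. Regiocontrol comes from atromentin locked as its o-quinone tautomer by a di-tert-butylsilylene bridge, so reduction frees exactly the adjacent pair of hydroxyls.
3. The central ring is formed first in the core branch by head-to-tail double Claisen dimerisation of two carboxyl-activated 4-hydroxyphenylpyruvic acid units. This makes two C–C bonds in one flask and reaches the quinone oxidation level without an oxidant.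
4. The oxirane ring is formed in a parallel side-chain branch by oxygen-atom transfer to the E-olefin of crotyl alcohol under L-(+)-tartrate control, followed by Z-selective two-carbon olefination.
5. Ring order: six-membered carbocycle, then the temporary dioxasilole, with the oxirane made separately. The outer arenes are bought.

Assumption: a telescoped sequence in which no intermediate is isolated counts as one step, and (E)-but-2-en-1-ol of at least 96% E purity is used.

## Route

Step 1  
Reactants: 1 4-hydroxyphenylpyruvic acid (two molecules per product)  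
Product: 4 2,5-dihydroxy-3,6-bis[4-(tert-butyldimethylsilyloxy)phenyl]-1,4-benzoquinone (di-O-TBS-atromentin), via acyl imidazolide 2 (not isolated), via atromentin 3 (not isolated)  
Conditions: 1,1'-carbonyldiimidazole (1.05 equiv), THF, 0 °C to rt; MgCl2 (1.0 equiv), Et3N (1.2 equiv), MeCN, rt to 45 °C, Ar; then TBSCl (1.3 equiv), Et3N (1.5 equiv), rt; aq. citric acid work-up  
Reagents that add atoms: 1,1'-carbonyldiimidazole, `O=C(n1ccnc1)n1ccnc1` (its imidazolyl group is carried only by 2); tert-butyldimethylsilyl chloride, `CC(C)(C)[Si](C)(C)Cl`  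
Why: Proposed new method: carbonyldiimidazole turns the acid into acyl imidazolide 2 (a stand-in for an enzyme-bound thioester) and MgCl2/Et3N converts it fully into the five-membered magnesium chelate of its Z-enolate, which hides the ketone (starving the usual aldol–lactonisation to a butenolide) while polarising the acyl carbon, so the benzylic carbon of one unit attacks the acyl imidazole of a second (Claisen) and the open-chain enolate closes head-to-tail (Dieckmann, six-membered ring) to the tetraketone tautomer of 3, whose double deprotonation to the magnesium dihydroxyquinonate is the irreversible sink into which reversible O-acyl adducts (enol esters, aryl esters, pyrandiones) are drained by imidazole-mediated acyl transfer; the closest known reaction types are Masamune–Brooks C-acylation of magnesium enolates by acyl imidazoles, the dimerising Claisen–Dieckmann synthesis of succinylsuccinates and the base-induced acyl shift of 6-arylidenepyran-2,5-diones to terphenylquinones, after which the imidazole already in the flask serves a routine TBSCl silylation of the two phenols, any silyl group on the acidic quinone hydroxyls falls off on work-up, and no stereocentre is formed.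

Step 2  
Reactants: 4 di-O-TBS-atromentin  
Product: 5 2,2-di-tert-butyl-4,7-bis[4-(tert-butyldimethylsilyloxy)phenyl]-1,3,2-benzodioxasilole-5,6-dione (silylene-locked o-quinone tautomer)  
Conditions: Et3N (2.2 equiv), CH2Cl2, -78 °C; tBu2Si(OTf)2 (1.02 equiv, slow addition), -78 to 0 °C; hexane dilution, filtration, short plug of neutral silica (no water)  
Reagents that add atoms: di-tert-butylsilyl bis(trifluoromethanesulfonate), `CC(C)(C)[Si](OS(=O)(=O)C(F)(F)F)(OS(=O)(=O)C(F)(F)F)C(C)(C)C`  
Why: Proposed new method: the dianion of 4 consists of two independent vinylogous carboxylates so all four ring oxygens carry charge, and once the first Si–O bond is made the only oxygen within reach of the remaining Si–OTf is the neighbouring one, so five-membered ring closure irreversibly fixes the 4,5-dioxy-1,2-benzoquinone tautomer and can happen only once per molecule; the closest known reaction types are Corey–Hopkins di-tert-butylsilylene protection of 1,2-diols and catechols and the known interception of 2,5-dihydroxybenzoquinones through their o-quinone tautomer (dihydroxyphenazines with 1,2-diamines).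

Step 3  
Reactants: 6 (E)-but-2-en-1-ol (crotyl alcohol)  
Product: 7 (2S,3S)-2,3-epoxybutan-1-ol  
Conditions: Ti(OiPr)4 (5 mol %), L-(+)-diisopropyl tartrate (6 mol %), tBuOOH (1.5 equiv, anhydrous), 4 Å MS, CH2Cl2, -20 °C; non-aqueous work-up, distillation  
Reagents that add atoms: tert-butyl hydroperoxide, `CC(C)(C)OO`  
Why: Sharpless asymmetric epoxidation, in which the allylic alcohol binds to the titanium–tartrate complex, L-(+)-tartrate directs the peroxide oxygen to the olefin face that gives the (2S,3S)-epoxide (typically 90–95% ee), and the E-geometry is carried stereospecifically into the trans relationship, so both stereocentres of a side chain are set here.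

Step 4  
Reactants: 7 (2S,3S)-2,3-epoxybutan-1-ol; 8 methyl bis(2,2,2-trifluoroethyl)phosphonoacetate  
Product: 10 methyl (2Z,4S,5S)-4,5-epoxyhex-2-enoate, via epoxy aldehyde 9 (not isolated)  
Conditions: IBX (1.3 equiv), EtOAc, 75 °C, then 0 °C, filter, dry filtrate over 4 Å MS; filtrate added to 8 (1.15 equiv), KN(SiMe3)2 (1.1 equiv), 18-crown-6 (3 equiv), THF, -78 °C  
Reagents that add atoms: methyl bis(2,2,2-trifluoroethyl)phosphonoacetate (compound 8), `COC(=O)CP(=O)(OCC(F)(F)F)OCC(F)(F)F`  
Why: IBX oxidation stops at the volatile aldehyde 9 without touching the epoxide or its alpha stereocentre, and the Still–Gennari variant of the Horner–Wadsworth–Emmons reaction (electron-poor phosphonate, dissociated potassium ion) makes elimination from the kinetic adduct faster than its reversal, giving the Z-enoate (typically above 10:1) with no new stereocentre.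

Step 5  
Reactants: 10 methyl (2Z,4S,5S)-4,5-epoxyhex-2-enoate  
Product: 11 potassium (2Z,4S,5S)-4,5-epoxyhex-2-enoate  
Conditions: KOSiMe3 (1.05 equiv), Et2O, 0 °C to rt; salt filtered under Ar, washed with Et2O, used the same day  
Reagents that add atoms: potassium trimethylsilanolate, `C[Si](C)(C)[O-].[K+]`  
Why: Anhydrous silanolate ester cleavage (Laganis–Chenard) removes the methyl ester without water or acid and the carboxylate precipitates, so the free Z-acid, which would cyclise onto its own epoxide to a hydroxy lactone, is never formed and the olefin geometry and both stereocentres are untouched.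

Step 6  
Reactants: 5 silylene-locked o-quinone; 11 potassium (2Z,4S,5S)-4,5-epoxyhex-2-enoate (2.4 equiv)  
Product: 14 2,2-di-tert-butyl-4,7-bis[4-(tert-butyldimethylsilyloxy)phenyl]-1,3,2-benzodioxasilole-5,6-diyl bis[(2Z,4S,5S)-4,5-epoxyhex-2-enoate], via catechol 12 (not isolated), via mixed anhydride 13 (not isolated)  
Conditions: (a) 5, H2 (1 atm), Pd/C (5 mol %), THF, rt, 20 min, filtered and sparged under Ar; (b) 11, 2,4,6-Cl3C6H2COCl (2.4 equiv), THF, 0 °C, 30 min; (c) solution of 12 added to 13, Et3N (3 equiv), DMAP (0.1 equiv), -20 to 0 °C; pH 6 buffer work-up  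
Reagents that add atoms: 2,4,6-trichlorobenzoyl chloride, `O=C(Cl)c1c(Cl)cc(Cl)cc1Cl` (its aroyl group is carried only by 13)  
Why: Catalytic hydrogenation reduces only the o-quinone to the air-sensitive catechol 12, whose two free hydroxyls are by construction the adjacent pair, and Yamaguchi esterification through 13 (attack at the unhindered enoyl carbonyl) acylates both at low temperature with little DMAP to limit Z-to-E isomerisation, while joining two enantioenriched acyl groups to one achiral core diverts the minor enantiomer mainly into a separable meso-type diastereomer (Horeau amplification).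

Step 7  
Reactants: 14 protected diester  
Product: 15 4,5-dihydroxy-3,6-bis(4-hydroxyphenyl)benzene-1,2-diyl bis[(2Z,4S,5S)-4,5-epoxyhex-2-enoate] (CNP0249450.1)  
Conditions: Et3N·3HF (8 equiv), THF, 0 °C to rt, Ar; degassed pH 7 buffer work-up, chromatography with degassed solvents  
Reagents that add atoms: none  
Why: Fluoride-mediated desilylation driven by Si–F bond strength, in which the weakly acidic and non-basic Et3N·3HF cleaves the two aryl TBS ethers and the strained catechol silylene at or below room temperature, conditions that do not open epoxides, generate no phenoxide able to attack the aryl esters, and leave the Z-enoates and all four stereocentres untouched.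

## Compound list

1 | 4-hydroxyphenylpyruvic acid | `O=C(O)C(=O)Cc1ccc(O)cc1` | starting material  
2 | 3-(4-hydroxyphenyl)-1-(imidazol-1-yl)propane-1,2-dione (acyl imidazolide of 1, present as its magnesium Z-enolate) | `O=C(Cc1ccc(O)cc1)C(=O)n1ccnc1` | intermediate  
3 | atromentin, 2,5-dihydroxy-3,6-bis(4-hydroxyphenyl)-1,4-benzoquinone | `O=C1C(O)=C(c2ccc(O)cc2)C(=O)C(O)=C1c1ccc(O)cc1` | intermediate  
4 | 2,5-dihydroxy-3,6-bis[4-(tert-butyldimethylsilyloxy)phenyl]-1,4-benzoquinone | `O=C1C(O)=C(c2ccc(O[Si](C)(C)C(C)(C)C)cc2)C(=O)C(O)=C1c1ccc(O[Si](C)(C)C(C)(C)C)cc1` | intermediate  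
5 | 2,2-di-tert-butyl-4,7-bis[4-(tert-butyldimethylsilyloxy)phenyl]-1,3,2-benzodioxasilole-5,6-dione | `O=C1C(=O)C(c2ccc(O[Si](C)(C)C(C)(C)C)cc2)=C2O[Si](C(C)(C)C)(C(C)(C)C)OC2=C1c1ccc(O[Si](C)(C)C(C)(C)C)cc1` | intermediate  
6 | (E)-but-2-en-1-ol | `C/C=C/CO` | starting material  
7 | (2S,3S)-2,3-epoxybutan-1-ol | `C[C@@H]1O[C@H]1CO` | intermediate  
8 | methyl bis(2,2,2-trifluoroethyl)phosphonoacetate | `COC(=O)CP(=O)(OCC(F)(F)F)OCC(F)(F)F` | starting material  
9 | (2R,3S)-2,3-epoxybutanal | `C[C@@H]1O[C@H]1C=O` | intermediate  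
10 | methyl (2Z,4S,5S)-4,5-epoxyhex-2-enoate | `C[C@@H]1O[C@H]1/C=C\C(=O)OC` | intermediate  
11 | potassium (2Z,4S,5S)-4,5-epoxyhex-2-enoate | `C[C@@H]1O[C@H]1/C=C\C(=O)[O-].[K+]` | intermediate  
12 | 2,2-di-tert-butyl-4,7-bis[4-(tert-butyldimethylsilyloxy)phenyl]-1,3,2-benzodioxasilole-5,6-diol | `Oc1c(O)c(-c2ccc(O[Si](C)(C)C(C)(C)C)cc2)c2O[Si](C(C)(C)C)(C(C)(C)C)Oc2c1-c1ccc(O[Si](C)(C)C(C)(C)C)cc1` | intermediate  
13 | (2Z,4S,5S)-4,5-epoxyhex-2-enoic 2,4,6-trichlorobenzoic anhydride | `C[C@@H]1O[C@H]1/C=C\C(=O)OC(=O)c1c(Cl)cc(Cl)cc1Cl` | intermediate  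
14 | 2,2-di-tert-butyl-4,7-bis[4-(tert-butyldimethylsilyloxy)phenyl]-1,3,2-benzodioxasilole-5,6-diyl bis[(2Z,4S,5S)-4,5-epoxyhex-2-enoate] | `C[C@@H]1O[C@H]1/C=C\C(=O)Oc1c(OC(=O)/C=C\[C@@H]2O[C@H]2C)c(-c2ccc(O[Si](C)(C)C(C)(C)C)cc2)c2O[Si](C(C)(C)C)(C(C)(C)C)Oc2c1-c1ccc(O[Si](C)(C)C(C)(C)C)cc1` | intermediate  
15 | 4,5-dihydroxy-3,6-bis(4-hydroxyphenyl)benzene-1,2-diyl bis[(2Z,4S,5S)-4,5-epoxyhex-2-enoate] | `C[C@@H]1O[C@H]1/C=C\C(=O)Oc1c(OC(=O)/C=C\[C@@H]2O[C@H]2C)c(-c2ccc(O)cc2)c(O)c(O)c1-c1ccc(O)cc1` | target  

## Step count and risks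

Total step count: 7.

Longest linear sequence: 5 steps (6 to 7 to 10 to 11 to 14 to 15, which are steps 3, 4, 5, 6 and 7). The core branch has 4 steps (steps 1, 2, 6 and 7).

### Step 1 (dimerisation)

The arylpyruvate may follow its usual aldol–lactonisation to a butenolide dimer, or it may stall at O-acyl oligomers.

The fallback sets out from 1 and comes back at 4. It separates the nucleophile and electrophile roles instead of relying on self-sorting.

- Compound 1 is condensed through its enol and carboxyl groups with 2,2-dimethoxypropane (cat. camphorsulfonic acid, acetone). This gives (Z)-5-(4-hydroxybenzylidene)-2,2-dimethyl-1,3-dioxolan-4-one F1, a monomer with no ketone and an activated lactone carbonyl.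
- Silylation (TBSCl, imidazole) gives (Z)-5-[4-(tert-butyldimethylsilyloxy)benzylidene]-2,2-dimethyl-1,3-dioxolan-4-one F2.
- NaOMe (0.5 equiv, THF, -78 °C) opens half of F2, with loss of acetone, to sodium (Z)-1-methoxy-1-oxo-3-[4-(tert-butyldimethylsilyloxy)phenyl]prop-2-en-2-olate F3.
- F3 C-acylates the untouched, neutral half of F2 at its lactone carbonyl, the way ester enolates attack 5-arylidenedioxolanones in pulvinone syntheses. Loss of a second acetone gives methyl 3,6-bis[4-(tert-butyldimethylsilyloxy)phenyl]-2,4,5-trioxohexanoate F4 as its enolate.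
- NaN(SiMe3)2 (1 equiv per F4) triggers the Dieckmann closure, and acidic work-up delivers 4.

### Step 2 (trapping of the o-quinone tautomer)

Intermolecular silylation may compete, and the vinylogous silyl ester may be too easily hydrolysed.

The fallback sets out from 4 and comes back at 12. It gives up the tautomer trap and desymmetrises at the hydroquinone level.

- Compound 4 is hydrogenated (H2, Pd/C, THF) to 3,6-bis[4-(tert-butyldimethylsilyloxy)phenyl]benzene-1,2,4,5-tetraol F5.
- F5 is treated with tBu2Si(OTf)2 (0.9 equiv, 2,6-lutidine, CH2Cl2, -78 °C, slow addition). The silylene can only span an adjacent pair, so the mono-bridged product is 12 itself, with a statistical ceiling of about 50%.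
- Compound 12 is separated under Ar from 2,2,6,6-tetra-tert-butyl-4,8-bis[4-(tert-butyldimethylsilyloxy)phenyl]benzo[1,2-d:4,5-d']bis[1,3,2]dioxasilole F6 and from unreacted F5.
- Air re-oxidises the recovered F5 to 4 for recycling, and 12 enters step 6 at stage (c).

### Step 6 (double acylation)

Compounds 11 or 13 may lactonise onto the epoxide, DMAP may isomerise Z to E, and the second acylation of the hindered catechol may be slow.

The fallback sets out from 12 and 9 and comes back at 14. It builds the Z-olefins on the core, so no epoxy acid or activated epoxy acyl species is needed.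

- Compound 12 is esterified with commercial [bis(2,2,2-trifluoroethoxy)phosphoryl]acetic acid (EDC·HCl, cat. DMAP, CH2Cl2, 0 °C). This gives 2,2-di-tert-butyl-4,7-bis[4-(tert-butyldimethylsilyloxy)phenyl]-1,3,2-benzodioxasilole-5,6-diyl bis{[bis(2,2,2-trifluoroethoxy)phosphoryl]acetate} F7.
- A double Still–Gennari olefination (KN(SiMe3)2, 18-crown-6, THF, -78 °C) with a dried solution of aldehyde 9 (2.5 equiv, made as in step 4) installs both Z-enoates at once and gives 14.
- The low temperature keeps the stabilised phosphonate anion from expelling aryloxide.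

## Further compounds

F1 | step 1 | (Z)-5-(4-hydroxybenzylidene)-2,2-dimethyl-1,3-dioxolan-4-one | `CC1(C)OC(=O)/C(O1)=C/c2ccc(O)cc2`  
F2 | step 1 | (Z)-5-[4-(tert-butyldimethylsilyloxy)benzylidene]-2,2-dimethyl-1,3-dioxolan-4-one | `CC1(C)OC(=O)/C(O1)=C/c2ccc(O[Si](C)(C)C(C)(C)C)cc2`  
F3 | step 1 | sodium (Z)-1-methoxy-1-oxo-3-[4-(tert-butyldimethylsilyloxy)phenyl]prop-2-en-2-olate | `COC(=O)/C([O-])=C/c1ccc(O[Si](C)(C)C(C)(C)C)cc1.[Na+]`  
F4 | step 1 | methyl 3,6-bis[4-(tert-butyldimethylsilyloxy)phenyl]-2,4,5-trioxohexanoate (enolised, C3 not defined) | `COC(=O)C(=O)C(c1ccc(O[Si](C)(C)C(C)(C)C)cc1)C(=O)C(=O)Cc1ccc(O[Si](C)(C)C(C)(C)C)cc1`  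
F5 | step 2 | 3,6-bis[4-(tert-butyldimethylsilyloxy)phenyl]benzene-1,2,4,5-tetraol | `Oc1c(O)c(-c2ccc(O[Si](C)(C)C(C)(C)C)cc2)c(O)c(O)c1-c1ccc(O[Si](C)(C)C(C)(C)C)cc1`  
F6 | step 2 | 2,2,6,6-tetra-tert-butyl-4,8-bis[4-(tert-butyldimethylsilyloxy)phenyl]benzo[1,2-d:4,5-d']bis[1,3,2]dioxasilole | `CC(C)(C)[Si]1(C(C)(C)C)Oc2c(O1)c(-c1ccc(O[Si](C)(C)C(C)(C)C)cc1)c1O[Si](C(C)(C)C)(C(C)(C)C)Oc1c2-c1ccc(O[Si](C)(C)C(C)(C)C)cc1`  
F7 | step 6 | 2,2-di-tert-butyl-4,7-bis[4-(tert-butyldimethylsilyloxy)phenyl]-1,3,2-benzodioxasilole-5,6-diyl bis{[bis(2,2,2-trifluoroethoxy)phosphoryl]acetate} | `O=C(CP(=O)(OCC(F)(F)F)OCC(F)(F)F)Oc1c(OC(=O)CP(=O)(OCC(F)(F)F)OCC(F)(F)F)c(-c2ccc(O[Si](C)(C)C(C)(C)C)cc2)c2O[Si](C(C)(C)C)(C(C)(C)C)Oc2c1-c1ccc(O[Si](C)(C)C(C)(C)C)cc1`  
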